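(The readings are calculated for an exercise, noise included.)

Amounts come first: how much X ends up in chains, and how many chains share it.

| setting | south | south-east | flask |
|---|---|---|---|
| X | 0.80 M | 0.54 M | 0.80 M |
| E | 0.080 M | 0.080 M | 0.0800 M |
| G | 1 mol% | 1 mol% | 1 mol% |
| remark | the very flask that is asked about, followed so far | run made earlier |  |
| time |  |  | 15 h |

- south (time / min: J / %, X / %): 12.0: 3, 93; 25.0: 9, 84; 40.0: 15, 78; 50.0: 21, 74; 60.0: 20, 73; 80.0: 27, 62
- south-east (time / h: J / %, X / %): 0.417: 4, 87; 1.33: 19, 68; 2.00: 28, 60; 3.00: 34, 47; 5.00: 47, 39; 6.00: 53, 31

(scatter of a reading: 1.5 percentage points)

- whether the average number of monomer units in a chain (chains begun, living or dead) reaches 300 by 15 h (no / yes)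
- average number of monomer units in a chain (chains begun, living or dead) at 15 h

- the average divides the monomer in chains by the number of chains begun, living and dead together
- the earlier runs do not show the number of chains; that part of a forecast is a guess

At the last readings, X missing from both X and J is 0.0880 M in the south run and 0.0864 M in the south-east run, close to the 0.0800 M of E, so E appears to take X one to one. The number of chains is a guess: one per G, 0.00800 M in this flask.

Length is then X not taken by E, divided by G. Each input of this flask can be doubled in turn. A loading of 2.00% G gives 45.0, 0.160 M E gives 80.0, and 1.60 M X at the same loading gives 95.0. Doubled, G therefore moves the length further than E or X does, and it is the number to know well.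

As charged, this quotient is 90.0, the full-use length (the degree of polymerisation at full conversion). Time matters through the approach to it. The south run's 27% of J at 80.0 min reads as a first-order rate of 0.268 h⁻¹, and as an estimate that rate leaves 1.80% of the available X at 15 h. The reckoning here therefore commits to 88.4.

The forecast says no, with a length of 87 (range 45 to 180), a little below that figure, and holds that “growth looks living, with active centres proportional to G”.

The flask answers no, with a length of 83.3, which is 92.6% of the full-use length.

    X + G → Z + J (k = 0.185 M⁻¹ min⁻¹)
    X + Z → J + Z, rate k2*[Z]*[X] (k = 0.599 M⁻¹ min⁻¹)
    Z → L (k = 0.00125 min⁻¹)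
    E + X → D (k = 0.0504 M⁻¹ min⁻¹)

The length stands this near in part because G falls to 0% of its charge, so chains stop beginning. In the run with G held at its charge, the length at 15 h is 12.4 against 83.3. With 4 mol% of G the full-use length is 22.5, and that flask reaches 22.8, with 0% of its X and 11% of its E left, and with D at 8.93% of the X charged against the 10.0% that the quotient sets aside.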